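**Retrosynthetic overview**

- Sophonorol F (25, 3S) is reached from ketol 23 by removing the MOM group at O4′ and the ethyl group at O5. Ring C is closed last, by a carbene-catalysed aldehyde–ketone benzoin reaction that forms C3–C4 and sets C3.
- Keto aldehyde 22 is cut at the O1–C2 ether bond into salicylaldehyde 15 (ring A) and phenacyl bromide 21 (ring B, from 2,4-dihydroxyacetophenone).
- Aldehyde 15 comes from phenol 13 by ortho-formylation (C4–C4a) at the only free position next to the C8a hydroxyl.
- The strategy rests on ring A, a phloroglucinol ring whose three oxygens (O1 on C8a, OH on C5, OMe on C7) all differ and whose prenyl group sits on C8 between C7 and C8a. It is built in one operation from 3-ethoxycyclobutenone 4 and ynol ether 8 (bonds C8–C8a, C6–C7, C4a–C8a).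
- Ring order: ring A (step 3), then ring C (step 10); ring B is bought in.

Key step: step 3

Assumption: the aminoindanol-derived triazolium salt is used as the enantiomer that delivers the (3S) ketol in step 10.

**Route**

Step 1
Reactants: 1 ethoxyacetylene; 2 acetone
Product: 4 3-ethoxycyclobut-2-en-1-one, via ketene 3 (not isolated)
Conditions: ketene from 2 (hot-filament pyrolysis, ca. 700 °C) passed into 1, CH2Cl2, 0 °C
Reagents that add atoms: none
Why: Thermal (2+2) cycloaddition of ketene to an ynol ether, in which the nucleophilic terminal alkyne carbon bonds to the ketene carbonyl carbon, is the established entry to 3-alkoxycyclobutenones and needs no catalyst.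

Step 2
Reactants: 5 chloroacetaldehyde dimethyl acetal; 6 prenyl bromide
Product: 8 1-methoxy-5-methylhex-4-en-1-yne, via lithium methoxyacetylide 7 (not isolated)
Conditions: LiNH2 (3 equiv), liq. NH3, −33 °C; then 6, THF, −78 → −33 °C
Reagents that add atoms: lithium amide, [Li+].[NH2-] (its lithium is carried only by 7)
Why: Twofold elimination from the chloroacetal and deprotonation consume exactly three equivalents of amide to give the alkoxyacetylide, whose SN2 alkylation at a primary allylic bromide is the standard synthesis of 1-alkoxy-1-alkynes, and no free amide remains to isomerise the skipped enyne.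

Step 3
Reactants: 4 3-ethoxycyclobut-2-en-1-one; 8 1-methoxy-5-methylhex-4-en-1-yne
Product: 13 5-ethoxy-3-methoxy-2-(3-methylbut-2-en-1-yl)phenol, via 3-ethoxyvinylketene 9 (not isolated), via 4-(1-ethoxyethenyl)cyclobutenone 10 (not isolated), via dienylketene 11 (not isolated), via cyclohexa-2,4-dienone 12 (not isolated)
Conditions: 4 (1.5 equiv), toluene, 80 → 110 °C, sealed tube; then K2CO3, MeOH, rt
Reagents that add atoms: none
Why: Danheiser benzannulation: four-electron electrocyclic opening of 4 gives vinylketene 9, which adds to the ynol ether in a (2+2) sense, the nucleophilic prenyl-bearing alkyne carbon bonding to the ketene carbonyl carbon, to give 10. Four-electron opening of 10 gives dienylketene 11, which closes ring A by six-electron electrocyclisation (bond C4a–C8a) to dienone 12, and this tautomerises to phenol 13. The closest known reaction type is the thermal annulation of cyclobutenones with alkoxy- and siloxyalkynes to resorcinol monoethers; only the 3-alkoxy group on the cyclobutenone is less common. No stereocentre is formed. The step needs regioselectivity, and the polarisation of the ynol ether secures it: the ketene carbonyl becomes the free C8a hydroxyl next to the C8 prenyl group, the methoxy carbon becomes C7 and the ethoxy carbon C5 (a concerted 4+2 pathway would lead to the same phenol). The methyl ynol ether cannot lose an alkene by retro-ene fragmentation on heating, and the closing methanolysis returns 13 from any aryl ester formed when the phenol traps a ketene.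

Step 4
Reactants: 13 5-ethoxy-3-methoxy-2-(3-methylbut-2-en-1-yl)phenol
Product: 15 6-ethoxy-2-hydroxy-4-methoxy-3-(3-methylbut-2-en-1-yl)benzaldehyde, via salicyl alcohol 14 (not isolated)
Conditions: MgCl2, Et3N, (CH2O)n, MeCN, 80 °C; aq. citric acid work-up
Reagents that add atoms: paraformaldehyde, as formaldehyde C=O
Why: In this magnesium-mediated ortho-formylation (Casnati–Skattebøl reaction) the magnesium phenoxide delivers formaldehyde only ortho to oxygen, where C4a is the single free position, and a second formaldehyde oxidises the salicyl alkoxide by hydride transfer under non-acidic conditions that spare the prenyl group.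

Step 5
Reactants: 16 2,4-dihydroxyacetophenone; 6 prenyl bromide
Product: 17 1-[2,4-dihydroxy-3-(3-methylbut-2-en-1-yl)phenyl]ethan-1-one
Conditions: KOH (10% aq.), 0 °C → rt
Reagents that add atoms: none
Why: C-Alkylation of the resacetophenone phenoxide in water goes preferentially to C3, the carbon flanked by both hydroxyls, a known nuclear prenylation whose modest efficiency is acceptable at this cheap first stage because the O-prenyl and 5-prenyl by-products are separable.

Step 6
Reactants: 17 1-[2,4-dihydroxy-3-(3-methylbut-2-en-1-yl)phenyl]ethan-1-one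
Product: 18 1-[2-hydroxy-4-(methoxymethoxy)-3-(3-methylbut-2-en-1-yl)phenyl]ethan-1-one
Conditions: MOMCl (1.1 equiv), K2CO3, acetone, 0 °C → rt
Reagents that add atoms: chloromethyl methyl ether, COCCl
Why: Williamson-type acetal formation is selective for the 4-hydroxyl because the 2-hydroxyl is held in a hydrogen bond to the acetyl carbonyl.

Step 7
Reactants: 18 1-[2-hydroxy-4-(methoxymethoxy)-3-(3-methylbut-2-en-1-yl)phenyl]ethan-1-one
Product: 19 1-[2-methoxy-4-(methoxymethoxy)-3-(3-methylbut-2-en-1-yl)phenyl]ethan-1-one
Conditions: MeI, K2CO3, DMF, 40 °C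
Reagents that add atoms: iodomethane, CI
Why: Williamson O-methylation of the remaining chelated phenol needs only these slightly more forcing conditions, to which the MOM acetal, the prenyl group and the methyl ketone are inert.

Step 8
Reactants: 19 1-[2-methoxy-4-(methoxymethoxy)-3-(3-methylbut-2-en-1-yl)phenyl]ethan-1-one
Product: 21 2-bromo-1-[2-methoxy-4-(methoxymethoxy)-3-(3-methylbut-2-en-1-yl)phenyl]ethan-1-one, via trimethylsilyl enol ether 20 (not isolated)
Conditions: LiN(SiMe3)2, Me3SiCl, THF, −78 °C; then NBS, THF, −78 → 0 °C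
Reagents that add atoms: N-bromosuccinimide, O=C1CCC(=O)N1Br; chlorotrimethylsilane, C[Si](C)(C)Cl (its silyl group is carried only by 20)
Why: Kinetic enolisation and silylation followed by electrophilic bromination of the silyl enol ether with NBS at low temperature halogenates the methyl ketone only, whereas Br2 or acid-catalysed bromination would attack the trisubstituted prenyl alkene and the acetal.

Step 9
Reactants: 15 6-ethoxy-2-hydroxy-4-methoxy-3-(3-methylbut-2-en-1-yl)benzaldehyde; 21 2-bromo-1-[2-methoxy-4-(methoxymethoxy)-3-(3-methylbut-2-en-1-yl)phenyl]ethan-1-one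
Product: 22 6-ethoxy-4-methoxy-2-{2-[2-methoxy-4-(methoxymethoxy)-3-(3-methylbut-2-en-1-yl)phenyl]-2-oxoethoxy}-3-(3-methylbut-2-en-1-yl)benzaldehyde
Conditions: K2CO3, DMF, 0 °C → rt
Reagents that add atoms: none
Why: Williamson etherification of the phenoxide with a highly reactive phenacyl bromide proceeds at or below room temperature, mild enough that Rap–Stoermer aldol condensation to a 2-aroylbenzofuran should not set in at the electron-rich, doubly ortho-substituted aldehyde.

Step 10
Reactants: 22 keto aldehyde
Product: 23 (3S)-5-ethoxy-3-hydroxy-7-methoxy-3-[2-methoxy-4-(methoxymethoxy)-3-(3-methylbut-2-en-1-yl)phenyl]-8-(3-methylbut-2-en-1-yl)-2,3-dihydro-4H-chromen-4-one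
Conditions: cis-2-(pentafluorophenyl)-5a,10b-dihydro-4H,6H-indeno[2,1-b][1,2,4]triazolo[4,3-d][1,4]oxazin-2-ium tetrafluoroborate (15 mol %, whichever enantiomer leads to the 3S ketol), Et3N (15 mol %), toluene, rt
Reagents that add atoms: none
Why: In this N-heterocyclic-carbene-catalysed intramolecular crossed aldehyde–ketone benzoin reaction the chiral triazolylidene turns the aldehyde into a Breslow intermediate whose acyl-anion carbon adds 6-exo to the ketone, closing ring C (bond C3–C4) and setting the C3 carbinol under catalyst control by face-selective attack inside the aminoindanol pocket, a known route to 3-aryl-3-hydroxychroman-4-ones under neutral, non-oxidising conditions that leave both prenyl groups alone.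

Step 11
Reactants: 23 MOM-protected ketol
Product: 24 (3S)-5-ethoxy-3-hydroxy-3-[4-hydroxy-2-methoxy-3-(3-methylbut-2-en-1-yl)phenyl]-7-methoxy-8-(3-methylbut-2-en-1-yl)-2,3-dihydro-4H-chromen-4-one
Conditions: HCl (1.5 M), MeOH–THF, 40 °C
Reagents that add atoms: none
Why: Acid-catalysed acetal exchange removes the MOM group under dilute conditions that are routine for prenylated phenols, and the C3 carbinol should not ionise because its cation would lie next to the C4 carbonyl, so the stereocentre is kept.

Step 12
Reactants: 24 5-O-ethyl ketol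
Product: 25 sophonorol F, (3S)-3,5-dihydroxy-3-[4-hydroxy-2-methoxy-3-(3-methylbut-2-en-1-yl)phenyl]-7-methoxy-8-(3-methylbut-2-en-1-yl)-2,3-dihydro-4H-chromen-4-one
Conditions: MgI2·OEt2 (5 equiv), THF, 65 °C; aq. NH4Cl, Na2S2O3
Reagents that add atoms: none
Why: In this chelation-assisted ether cleavage MgI2 binds the C4 carbonyl and the peri O5, so iodide dealkylates only the ether held in that six-membered chelate and leaves the unchelated C7 and C2′ methyl ethers, the C3 stereocentre and the prenyl groups untouched, as magnesium iodide demethylations of 5-methoxy-8-prenylflavanones suggest.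

**Compound list**

1 | ethoxyacetylene | CCOC#C | starting material
2 | acetone | CC(C)=O | starting material
3 | ketene | C=C=O | intermediate
4 | 3-ethoxycyclobut-2-en-1-one | CCOC1=CC(=O)C1 | intermediate
5 | chloroacetaldehyde dimethyl acetal | COC(CCl)OC | starting material
6 | prenyl bromide (1-bromo-3-methylbut-2-ene) | CC(C)=CCBr | starting material
7 | lithium methoxyacetylide | [Li]C#COC | intermediate
8 | 1-methoxy-5-methylhex-4-en-1-yne | COC#CCC=C(C)C | intermediate
9 | 3-ethoxybuta-1,3-dien-1-one (3-ethoxyvinylketene) | C=C(OCC)C=C=O | intermediate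
10 | 4-(1-ethoxyethenyl)-3-methoxy-2-(3-methylbut-2-en-1-yl)cyclobut-2-en-1-one | O=C1C(CC=C(C)C)=C(OC)C1C(OCC)=C | intermediate
11 | 5-ethoxy-3-methoxy-2-(3-methylbut-2-en-1-yl)hexa-1,3,5-trien-1-one, ketene carbon and ethoxyvinyl group cis on the C3=C4 bond | O=C=C(CC=C(C)C)/C(OC)=C\C(OCC)=C | intermediate
12 | 5-ethoxy-3-methoxy-2-(3-methylbut-2-en-1-yl)cyclohexa-2,4-dien-1-one | O=C1CC(OCC)=CC(OC)=C1CC=C(C)C | intermediate
13 | 5-ethoxy-3-methoxy-2-(3-methylbut-2-en-1-yl)phenol | Oc1cc(OCC)cc(OC)c1CC=C(C)C | intermediate
14 | 3-ethoxy-2-(hydroxymethyl)-5-methoxy-6-(3-methylbut-2-en-1-yl)phenol (present as its magnesium salt) | OCc1c(O)c(CC=C(C)C)c(OC)cc1OCC | intermediate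
15 | 6-ethoxy-2-hydroxy-4-methoxy-3-(3-methylbut-2-en-1-yl)benzaldehyde | O=Cc1c(O)c(CC=C(C)C)c(OC)cc1OCC | intermediate
16 | 2,4-dihydroxyacetophenone | CC(=O)c1ccc(O)cc1O | starting material
17 | 1-[2,4-dihydroxy-3-(3-methylbut-2-en-1-yl)phenyl]ethan-1-one | CC(=O)c1ccc(O)c(CC=C(C)C)c1O | intermediate
18 | 1-[2-hydroxy-4-(methoxymethoxy)-3-(3-methylbut-2-en-1-yl)phenyl]ethan-1-one | CC(=O)c1ccc(OCOC)c(CC=C(C)C)c1O | intermediate
19 | 1-[2-methoxy-4-(methoxymethoxy)-3-(3-methylbut-2-en-1-yl)phenyl]ethan-1-one | CC(=O)c1ccc(OCOC)c(CC=C(C)C)c1OC | intermediate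
20 | ({1-[2-methoxy-4-(methoxymethoxy)-3-(3-methylbut-2-en-1-yl)phenyl]ethenyl}oxy)trimethylsilane | C=C(O[Si](C)(C)C)c1ccc(OCOC)c(CC=C(C)C)c1OC | intermediate
21 | 2-bromo-1-[2-methoxy-4-(methoxymethoxy)-3-(3-methylbut-2-en-1-yl)phenyl]ethan-1-one | BrCC(=O)c1ccc(OCOC)c(CC=C(C)C)c1OC | intermediate
22 | 6-ethoxy-4-methoxy-2-{2-[2-methoxy-4-(methoxymethoxy)-3-(3-methylbut-2-en-1-yl)phenyl]-2-oxoethoxy}-3-(3-methylbut-2-en-1-yl)benzaldehyde | O=Cc1c(OCC)cc(OC)c(CC=C(C)C)c1OCC(=O)c1ccc(OCOC)c(CC=C(C)C)c1OC | intermediate
23 | (3S)-5-ethoxy-3-hydroxy-7-methoxy-3-[2-methoxy-4-(methoxymethoxy)-3-(3-methylbut-2-en-1-yl)phenyl]-8-(3-methylbut-2-en-1-yl)-2,3-dihydro-4H-chromen-4-one | COc1cc(OCC)c2c(c1CC=C(C)C)OC[C@@](O)(c1ccc(OCOC)c(CC=C(C)C)c1OC)C2=O | intermediate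
24 | (3S)-5-ethoxy-3-hydroxy-3-[4-hydroxy-2-methoxy-3-(3-methylbut-2-en-1-yl)phenyl]-7-methoxy-8-(3-methylbut-2-en-1-yl)-2,3-dihydro-4H-chromen-4-one | COc1cc(OCC)c2c(c1CC=C(C)C)OC[C@@](O)(c1ccc(O)c(CC=C(C)C)c1OC)C2=O | intermediate
25 | sophonorol F, (3S)-3,5-dihydroxy-3-[4-hydroxy-2-methoxy-3-(3-methylbut-2-en-1-yl)phenyl]-7-methoxy-8-(3-methylbut-2-en-1-yl)-2,3-dihydro-4H-chromen-4-one | COc1cc(O)c2c(c1CC=C(C)C)OC[C@@](O)(c1ccc(O)c(CC=C(C)C)c1OC)C2=O | target

**Step count**

Total: 12 steps. Longest linear sequence: 8 steps (steps 5 to 12, from 2,4-dihydroxyacetophenone 16); the ring A branch runs 7 steps.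

**Steps most likely to fail**

1. Step 3. The electron-rich vinylketene 9 and cyclobutenone 4 may dimerise or polymerise at the temperature needed for ring opening, or ketene trapping by the product phenol may outrun cycloaddition to the ynol ether. The fallback generates the same vinylketene photochemically at room temperature (second-generation Danheiser benzannulation); it sets out from ynol ether 8 and returns to the route at phenol 13. Ethyl vinyl ether is lithiated (t-BuLi, THF, −78 → 0 °C) and acylated with N-methoxy-N-methylacetamide to give 3-ethoxybut-3-en-2-one F1. Treatment with LiN(SiMe3)2 and CF3CO2CH2CF3 gives the trifluoroacetyl diketone F2, which is not isolated. Detrifluoroacetylative diazo transfer (MsN3, Et3N, water, MeCN) then gives 1-diazo-3-ethoxybut-3-en-2-one F3. Irradiation of F3 with 8 in CH2Cl2 at room temperature triggers a Wolff rearrangement to 9, which is intercepted by the alkyne as it forms, and brief warming to 80 °C should complete the electrocyclic cascade through 10, 11 and 12 to 13.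

2. Step 10. Facial selectivity may be poor when the Breslow intermediate adds to the hindered ortho-substituted aryl ketone, and slow carbene addition to the doubly ortho-alkoxylated aldehyde would leave time for reversible benzoin addition to erode it. The fallback sets C3 by reagent-controlled enolate oxidation; it sets out from keto aldehyde 22 and returns at ketol 23. An achiral carbene (from 2-(pentafluorophenyl)-6,7-dihydro-5H-pyrrolo[2,1-c][1,2,4]triazol-2-ium tetrafluoroborate and Et3N) cyclises 22 to the racemic ketol F4. SmI2 in THF–MeOH at −78 °C cleaves the C3–O bond next to the ketone to give isoflavanone F5. The sodium enolate of F5 (NaN(SiMe3)2, THF, −78 °C) is hydroxylated with the enantiomer of [(8,8-dimethoxycamphoryl)sulfonyl]oxaziridine that delivers the (3S) alcohol, a reagent class that works well on 5-alkoxychroman-4-one enolates and does not touch isolated alkenes at this temperature, to give 23.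

3. Step 12. Iodide attack at the ethyl carbon may be sluggish, so that prolonged heating with the Lewis acid lets the 3′-prenyl group cyclise onto the free 4′-hydroxyl or add HI. The fallback inverts and merges the two deprotections; it sets out from MOM ether 23, bypasses 24 and returns at target 25. BCl3 (4 equiv) in CH2Cl2 at −78 → −20 °C forms a boron chelate between O4 and O5 that cleaves the ethyl ether without heating, and the same reagent cleaves the MOM acetal while the 4′-oxygen stays masked as a borate until the cold aqueous quench.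

Further compounds
F1 | step 3 | 3-ethoxybut-3-en-2-one | CC(=O)C(=C)OCC
F2 | step 3 | 5-ethoxy-1,1,1-trifluorohex-5-ene-2,4-dione | C=C(OCC)C(=O)CC(=O)C(F)(F)F
F3 | step 3 | 1-diazo-3-ethoxybut-3-en-2-one | C=C(OCC)C(=O)C=[N+]=[N-]
F4 | step 10 | racemic 5-ethoxy-3-hydroxy-7-methoxy-3-[2-methoxy-4-(methoxymethoxy)-3-(3-methylbut-2-en-1-yl)phenyl]-8-(3-methylbut-2-en-1-yl)-2,3-dihydro-4H-chromen-4-one | COc1cc(OCC)c2c(c1CC=C(C)C)OCC(O)(c1ccc(OCOC)c(CC=C(C)C)c1OC)C2=O
F5 | step 10 | racemic 5-ethoxy-7-methoxy-3-[2-methoxy-4-(methoxymethoxy)-3-(3-methylbut-2-en-1-yl)phenyl]-8-(3-methylbut-2-en-1-yl)-2,3-dihydro-4H-chromen-4-one | COc1cc(OCC)c2c(c1CC=C(C)C)OCC(c1ccc(OCOC)c(CC=C(C)C)c1OC)C2=O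
F0 | step 12 | none | none
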